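The meeting had one question: after 5.0 d, which flask holds the most E, when the flasks differ in how D or L goes in?

common to all: Z 0.38 mol%
- ochre: D 10 mM; L 1.2 equiv; run made earlier
- blue: D 5 mM; L 1.2 equiv; run made earlier
- amber: D 7.5 mM; L 1.2 equiv; run made earlier
- green: D 10 mM; L 1.8 equiv; run made earlier
- maple: D 10 mM; L 1.20 equiv; everything together at the start; time 5.0 d
- alder: D 10 mM (fed, over 20 h); L 1.20 equiv; all else is in the flask from the start; the feed brings no volume worth counting; time 5.0 d
- larch: D 10 mM (fed, over 3.0 d); L 1.20 equiv; all else is in the flask from the start; the feed brings no volume worth counting; time 5.0 d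
- elm: D 10 mM; L 1.20 equiv (fed, over 3.0 d); all else is in the flask from the start; the feed brings no volume worth counting; time 5.0 d

| run | time / d | E / % |
|---|---|---|
| ochre | 0.417 | 17.0 |
| ochre | 0.833 | 29.9 |
| ochre | 2.00 | 49.7 |
| ochre | 5.00 | 68.6 |
| blue | 1.25 | 14.0 |
| blue | 2.50 | 24.4 |
| blue | 4.00 | 32.7 |
| blue | 5.00 | 37.3 |
| amber | 0.417 | 10.4 |
| amber | 0.833 | 19.4 |
| amber | 2.00 | 36.0 |
| amber | 5.00 | 56.2 |
| green | 0.625 | 32.7 |
| green | 1.67 | 58.3 |
| green | 3.00 | 71.3 |
| green | 5.00 | 78.5 |

(readings scatter by 0.3 percentage points)

- which flask leads in amount of E, in percent of the D charged ("all alike" within 1.5 percentage points) (maple / alder / larch / elm / all alike)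
- how much E is there at the end, in percent of the D charged: maple
- how much E is there at the end, in percent of the D charged: alder
- how much E is there at the end, in percent of the D charged: larch
- how much E is there at the end, in percent of the D charged: elm

- reactions considered so far: D + Z <-> Z + X; L + Z + X -> Z + E; D + L -> J

The chair noted that maple has ochre's charges, so its figure could be read from ochre's last reading, 68.6 %. One member then put larch at 3.50 d and called this figure the clock: time in the flask less half the feed time, multiplied by the square of the D charge over ochre's. Her grounds were that a steady feed delivers its portions, on average, that much late, and that the earlier runs seem to follow the squared charge.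

She tested this on amber, whose last reading stands at a clock of 2.81 d. A line in reciprocals through ochre's readings at 2.00 d and 5.00 d gives 57.3 % there, and amber read 56.2 %.

The same line gave her 67.1 % for alder. For larch it gave 61.9 %, and she took the same for elm, which has the same feed time.

The forecast's author argued that “feeding cannot change selectivity”, and forecast maple first, with 68.6 %, 66.9 %, 60.5 % and 61.5 % for maple, alder, larch and elm. The clock stood higher than the forecast for larch, and the minutes keep both figures.

The flasks end with 68.9 % in maple, 67.3 % in alder, 61.0 % in larch and 62.1 % in elm, so maple leads and the forecast stands.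

    D + Z ⇌ Z + X (K = 0.180, k = 5500 M⁻¹ h⁻¹)
    L + Z + X → Z + E (k = 3.60 × 10⁵ M⁻² h⁻¹)
    D + L → J (k = 0.420 M⁻¹ h⁻¹)

Larch's answer has moved by 5 points at a D charge of 11.2 mM with the equivalents of L and the loading of Z held, so a whole recipe made up that much stronger is one change that a run would show against the forecast. The clock there reads 4.43 d, and the line rises by 4.5 percentage points from its larch value.

Take larch with 6.0 mM of D: its clock is 1.26 d, about blue's final 1.25 d, so it should hold blue's 37.3 %. The neighbour ends at 37.8 %.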